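## The problem

The target is (2S)-naringenin carrying a (2S)-1-methylpiperidin-2-yl group at C6. It is a chroman-4-one (rings A and C) with the 4-hydroxyphenyl ring B at C2, and the piperidine is joined to ring A by one aryl–C(sp3) bond flanked by the C5 and C7 hydroxyls. The two stereocentres, C2 and C2'', lie on opposite edges of a flat, fully substituted arene and cannot steer one another, so each needs its own external control. Once C2'' is fixed, an error at C2 appears as a separable diastereomer. C2 is the fragile centre, because a flavanone opens to the 2'-hydroxychalcone by retro-oxa-Michael reaction under base and recloses without memory, so it is best made late. C2'' is a benzylic amine on a phloroglucinol-type ring and can ionise in strong acid or fragment in the retro-Mannich sense once the ortho hydroxyls are free. The free triphenol is also easily oxidised, so the three phenols should stay masked to the end and be released under neutral conditions. The enabling feature is that O1 on C8a stands para to C6. The ring A precursor is therefore a 4-substituted 3,5-dioxygenated phenol whose two ortho carbons are equivalent, and a halogen at either one defines C4a. Ring C is then only a carbonyl carbon (C4) between C4a and a two-carbon unit C3–C2 that ends at ring B, which is the pattern of a phenol, carbon monoxide and an aryl acetylene.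

## Retrosynthesis

**23 from 22.** The last cut removes only the three O-benzyl groups. Benzyl is preferred to methyl, whose Lewis-acid cleavage would open or epimerise the flavanone, and to acetal groups, whose removal by acid and heat endangers C2''. The precursor 22 is no simpler in skeleton. The benzyl ethers must outlast butyllithium, a Grignard reagent, brief acid, palladium under CO and a homogeneous ruthenium hydrogenation, which aryl benzyl ethers should do.

**22 from 20.** No skeletal bond is cut; C2 is flattened to the flavone 20 by removing two hydrogens across C2–C3. This is preferred to closing ring C at the flavanone level, because a flavone tolerates the amine base and heat of a ring-forming step. The stereocentre is then set last, by a catalyst acting on a rigid planar substrate. The forward step must add hydrogen to one face of C2=C3 under catalyst control and bring any over-reduced flavan-4-ol 21 back to the ketone.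

**20 from 15, 16 and 17 (key disconnection).** Three bonds are cut: C4a–C4, C4–C3 and O1–C2. Ring C disappears; C4 becomes carbon monoxide 16, and C2, C3 and ring B become the commercial alkyne 17. Two-component neighbours of the Baker–Venkataraman or aldol type would first need an acyl group placed on ring A by Friedel–Crafts chemistry beside an amine and benzyl ethers. An iodine is much easier to place. The forward reaction must let CO insertion outrun direct alkynylation and must close the ring in the 6-endo sense.

**15 from 14, and 14 from 13.** The C–I bond is cut, then the O–Si bond. Phenol 14 has only two unsubstituted ring carbons; they are equivalent and both ortho to the free hydroxyl. The iodination therefore has no regiochemical question, only mono- against di-substitution. The oxygen that becomes O1 stays silylated until this point, so that it is the single free phenol when iodine is introduced and when ring C is closed.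

**13 from 12, 12 from 10, and 10 from 7 and 8.** Three cuts take the piperidine apart:
- N–CH3, made forward by reductive methylation.
- N1''–C6'', made by intramolecular N-alkylation with a terminal chloride once the auxiliary is removed.
- C2''–C3'', made by adding the Grignard reagent 9 (from 8) to the sulfinyl aldimine 7; this step creates C2''.

Catalytic reduction of the corresponding cyclic imine would be shorter, but a ketimine flanked by a 2,6-bis(benzyloxy)aryl group is a doubtful substrate for enantioface discrimination. The auxiliary gives diastereomers that can be purified. The forward reactions need chair-type delivery from magnesium bound to the sulfinyl oxygen, and auxiliary removal without ionising the benzylic C–N bond.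

**7 from 5 and 6; 5 from 2; 2 from 1.** The C=N bond is cut to aldehyde 5 and (R)-tert-butanesulfinamide 6. The formyl–aryl bond is cut to arene 2, whose carbon between the two benzyloxy groups is the best-coordinated and most acidic ring position. The silyl ether 2 comes from commercial 1, which already has all three oxygens in place and benzyl groups on the two that stay masked.

## Roads not taken

**Alternative 1:** The cut is made at the piperidine, where N1''–C2'' and C2''–C3'' form together in a Petasis borono-Mannich reaction.
- Forward step: salicylaldehyde A2 (2-(benzyloxy)-6-hydroxy-4-(methoxymethoxy)benzaldehyde), N-methylbut-3-en-1-amine A3 and (E)-styrylboronic acid A4 would combine under a chiral biphenol to give allylic amine A1 with C2'' set. Ring-closing metathesis between the butenyl and styryl alkenes and hydrogenation would then close the piperidine.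
- Merits: three simple components, the N-methyl group in place from the start, catalytic control of C2'' and no stoichiometric auxiliary. For this fragment it is shorter than steps 3–6 of the chosen route.
- Weak points: the iminium ion of a 2,4,6-trioxygenated benzaldehyde is a poor electrophile. The substrate phenol itself binds boron, which opens an uncatalysed racemic channel beside the biphenol-bound one. The metathesis has to run beside a basic tertiary amine. In A1 the two oxygens flanking the piperidine are differentiated, so further protecting-group steps are needed before ring A regains its symmetry.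
- Comparison: this road solves only the piperidine and at best converges on phenol 14, leaving ring C and C2 unbuilt. The chosen plan concedes the shorter piperidine synthesis and sets against it a one-step construction of ring C from 15 and the purification of C2'' at the diastereomer stage.

**Alternative 2:** Here N1''–C2'' is made by C–H amination.
- Forward step: aryl sulfamate A6 (3-(benzyloxy)-2-(5-chloropentyl)-5-(methoxymethoxy)phenyl sulfamate) would be oxidised with PhI(OAc)2 under Rh2(S-nap)4 or its antipode. The rhodium nitrene inserts into the benzylic C–H bond and closes the six-membered benzoxathiazine dioxide A5. N-alkylation by the pendant chloride, excision of the SO2 tether and N-methylation would follow.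
- Merits: a C–H bond becomes the stereocentre, the tether selects the benzylic position, no organometallic addition to a crowded carbonyl derivative is needed, and chirality is catalytic.
- Weak points: the trioxygenated ring and its OCH2Ph and OCH2O hydrogens are themselves open to oxidation and nitrene attack. Enantiocontrol by the chiral carboxamidate is better established for alkyl sulfamate esters than for phenol-tethered ones. The SO2 bridge between a phenol oxygen and a dialkylated nitrogen must be removed under forcing conditions next to an acid-sensitive benzylic amine. A6 itself needs a differentiated, ortho-alkylated phloroglucinol.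
- Comparison: it is the more modern way to C2'' and avoids the auxiliary, but like Alternative 1 it ends at the piperidine. The chosen plan sets against it steps with close precedent on electron-rich arenes and no tether to remove.

**Alternative 3:** The cut is C4–C4a.
- Forward step: acid A8 ((3S)-3-{3,5-bis(benzyloxy)-4-[(2S)-1-methylpiperidin-2-yl]phenoxy}-3-(4-{[(benzyloxy)carbonyl]oxy}phenyl)propanoic acid), activated as its acid chloride or mixed trifluoroacetic anhydride, would acylate an ortho carbon of ring A and close ring C to chromanone A7. A8 would come from the same phenol 14 by Mitsunobu inversion of β-hydroxy ester A9 (ethyl (3R)-3-(4-{[(benzyloxy)carbonyl]oxy}phenyl)-3-hydroxypropanoate) and ester hydrolysis.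
- Merits: it uses the same symmetric phenol and so the same regiochemical advantage. C2 comes from a Noyori-type β-keto ester hydrogenation, which is more predictable in sense than the flavone hydrogenation chosen here. It reaches the flavanone oxidation level directly, without iodination, pressurised CO or a reduction–reoxidation pair. From 14 the step count is about the same.
- Weak points: C2 is carried through two steps that both threaten it. The Mitsunobu displacement at a secondary benzylic carbinol with a para oxygen can leak through ionisation or eliminate to the cinnamate, even with the carbonate in place. Activation of a β-aryloxy acid invites loss of the phenoxide (retro-oxa-Michael) and non-stereospecific recombination, while the ammonium group and benzyl ethers sit in an acidic medium.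
- Comparison: at its best this road is as short and more predictable at C2. The chosen plan sets against it that C2 is created only after every ring-forming event, under neutral conditions, on a flat substrate for which either antipode of the catalyst can be used.

Key step: step 9

Assumption: which antipode of the chiral carbene precursor directs hydrogen to the Re face of C2 (giving 2S) is not predicted here; both antipodes are accessible and the one that gives 2S is used.

## Route

Step 1
Reactants: 1 3,5-bis(benzyloxy)phenol
Product: 2 [3,5-bis(benzyloxy)phenoxy]tri(propan-2-yl)silane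
Conditions: i-Pr3SiCl, imidazole, DMF, 0 °C → rt
Reagents that add atoms: chlorotri(propan-2-yl)silane, CC(C)[Si](Cl)(C(C)C)C(C)C
Why: Standard O-silylation of a phenol; the triisopropylsilyl group is chosen because its bulk shields the flanking ring positions and the silicon atom from butyllithium and it should survive the Grignard and brief acid steps, yet leave with fluoride without touching the benzyl ethers.

Step 2
Reactants: 2 [3,5-bis(benzyloxy)phenoxy]tri(propan-2-yl)silane
Product: 5 2,6-bis(benzyloxy)-4-{[tri(propan-2-yl)silyl]oxy}benzaldehyde, via aryllithium 3 (not isolated), via lithium hemiaminal alkoxide 4 (not isolated)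
Conditions: n-BuLi, THF, −20 → 0 °C; DMF, 0 °C → rt; aq NH4Cl
Reagents that add atoms: N,N-dimethylformamide, CN(C)C=O
Why: Directed ortho-metalation: the one ring position flanked by two benzyloxy groups is deprotonated under cooperative coordination of both ether oxygens, while the positions next to the bulky, weakly directing silyloxy group are left alone. DMF traps the aryllithium as the hemiaminal alkoxide, which releases the aldehyde on aqueous work-up.

Step 3
Reactants: 5 2,6-bis(benzyloxy)-4-{[tri(propan-2-yl)silyl]oxy}benzaldehyde; 6 (R)-2-methylpropane-2-sulfinamide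
Product: 7 (R)-N-[(E)-(2,6-bis(benzyloxy)-4-{[tri(propan-2-yl)silyl]oxy}phenyl)methylidene]-2-methylpropane-2-sulfinamide
Conditions: Ti(OEt)4, THF, 60 °C
Reagents that add atoms: none
Why: Ti(OEt)4-mediated condensation of an aldehyde with tert-butanesulfinamide; the titanium alkoxide activates the hindered carbonyl and scavenges water, the (E)-aldimine forms and the sulfur stereocentre is untouched.

Step 4
Reactants: 7 (R)-N-[(E)-(2,6-bis(benzyloxy)-4-{[tri(propan-2-yl)silyl]oxy}phenyl)methylidene]-2-methylpropane-2-sulfinamide; 8 1-bromo-4-chlorobutane
Product: 10 (R)-N-[(1S)-1-(2,6-bis(benzyloxy)-4-{[tri(propan-2-yl)silyl]oxy}phenyl)-5-chloropentyl]-2-methylpropane-2-sulfinamide, via 4-chlorobutylmagnesium bromide 9 (not isolated)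
Conditions: Mg, Et2O, rt (8 to 9); then 7, CH2Cl2, −48 → −20 °C; aq NH4Cl
Reagents that add atoms: none
Why: Magnesium inserts into the C–Br bond of 8 in preference to C–Cl, and the Grignard reagent adds to the N-sulfinyl aldimine (auxiliary-controlled 1,2-addition). In the non-coordinating solvent the reaction should pass through the closed six-membered chair with magnesium bound to the sulfinyl oxygen and tert-butyl equatorial, which delivers the alkyl group to the Si face of the (R)-sulfinyl aldimine and sets C2'' as S. The minor diastereomer can be removed by chromatography at this stage.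

Step 5
Reactants: 10 (R)-N-[(1S)-1-(2,6-bis(benzyloxy)-4-{[tri(propan-2-yl)silyl]oxy}phenyl)-5-chloropentyl]-2-methylpropane-2-sulfinamide
Product: 12 (2S)-2-(2,6-bis(benzyloxy)-4-{[tri(propan-2-yl)silyl]oxy}phenyl)piperidine, via amine hydrochloride 11 (not isolated)
Conditions: HCl (4 M in 1,4-dioxane), MeOH, 0 °C; evaporate; K2CO3, NaI (cat.), MeCN, 60 °C
Reagents that add atoms: none
Why: Acidic methanolysis cleaves the S–N bond of the sulfinamide, and on basification the primary amine displaces the terminal chloride in a 6-exo-tet N-alkylation under iodide catalysis to close the piperidine. No bond at C2'' is broken, so its configuration is kept; the acid stage is cold and short because the trioxygenated benzylic position could otherwise ionise.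

Step 6
Reactants: 12 (2S)-2-(2,6-bis(benzyloxy)-4-{[tri(propan-2-yl)silyl]oxy}phenyl)piperidine
Product: 13 (2S)-2-(2,6-bis(benzyloxy)-4-{[tri(propan-2-yl)silyl]oxy}phenyl)-1-methylpiperidine
Conditions: aq HCHO, NaBH(OAc)3, AcOH (cat.), ClCH2CH2Cl, rt
Reagents that add atoms: formaldehyde, C=O
Why: Reductive amination (Borch-type N-methylation): the secondary amine condenses with formaldehyde and the hydride donor reduces the adduct as it forms, which avoids quaternisation. The phenol is still silylated, which tempers the ring toward Mannich-type attack by formaldehyde.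

Step 7
Reactants: 13 (2S)-2-(2,6-bis(benzyloxy)-4-{[tri(propan-2-yl)silyl]oxy}phenyl)-1-methylpiperidine
Product: 14 3,5-bis(benzyloxy)-4-[(2S)-1-methylpiperidin-2-yl]phenol
Conditions: Bu4NF, THF, 0 °C; aq NH4Cl
Reagents that add atoms: none
Why: Fluoride-induced cleavage of the aryl silyl ether frees the one phenol that will become O1; the benzyl ethers and the amine are inert.

Step 8
Reactants: 14 3,5-bis(benzyloxy)-4-[(2S)-1-methylpiperidin-2-yl]phenol
Product: 15 3,5-bis(benzyloxy)-2-iodo-4-[(2S)-1-methylpiperidin-2-yl]phenol
Conditions: N-iodosuccinimide (1.0 equiv), CF3CO2H (1.1 equiv), MeCN, −20 → 0 °C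
Reagents that add atoms: N-iodosuccinimide, O=C1CCC(=O)N1I
Why: Electrophilic aromatic iodination of an activated phenol: the two free ring positions are equivalent and both ortho to the hydroxyl, so one equivalent of the iodinating agent can only lead to 15. CF3CO2H keeps the amine protonated, which blocks N-iodination and ipso attack with retro-Mannich loss of the piperidine.

Step 9
Reactants: 15 3,5-bis(benzyloxy)-2-iodo-4-[(2S)-1-methylpiperidin-2-yl]phenol; 16 carbon monoxide; 17 1-(benzyloxy)-4-ethynylbenzene
Product: 20 5,7-bis(benzyloxy)-2-[4-(benzyloxy)phenyl]-6-[(2S)-1-methylpiperidin-2-yl]-4H-chromen-4-one, via ortho-hydroxyaryl ynone 18 (not isolated), via enaminone 19 (not isolated)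
Conditions: PdCl2(PPh3)2 (5 mol %), CO (20 bar), Et2NH, 100 °C
Reagents that add atoms: none
Why: The divalent palladium precatalyst is reduced in the amine/CO medium to zerovalent palladium, which inserts into the C–I bond of 15; CO inserts to give the aroylpalladium iodide, the acetylide formed from 17 and diethylamine is transferred to palladium, and reductive elimination gives the ynone 18 (C4a–C4 and C4–C3 formed). Diethylamine then adds to the ynone in the conjugate sense to give enaminone 19, and the phenol oxygen attacks the amine-bearing carbon (C2) with loss of diethylamine, which forms O1–C2 and closes ring C in the 6-endo mode by addition–elimination. The closest known reaction type is the carbonylative Sonogashira annulation of 2-iodophenols with terminal aryl acetylenes in a secondary amine, which gives flavones. No stereocentre is formed. The step needs CO insertion to outrun direct alkynylation, which a crowded, electron-rich arylpalladium, the absence of copper and CO pressure should secure. It needs 6-endo over 5-exo closure, which the enaminone pathway secures by placing the electrophilic carbon at C2, so the aurone is avoided. The site of ring fusion is fixed by the iodine, and the only free hydroxyl is the one next to it, the other two oxygens being benzylated. The tertiary amine of 15 is a spectator in the amine solvent and C2'' carries no acidic hydrogen under these conditions.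

Step 10
Reactants: 20 5,7-bis(benzyloxy)-2-[4-(benzyloxy)phenyl]-6-[(2S)-1-methylpiperidin-2-yl]-4H-chromen-4-one
Product: 22 (2S)-5,7-bis(benzyloxy)-2-[4-(benzyloxy)phenyl]-6-[(2S)-1-methylpiperidin-2-yl]-2,3-dihydro-4H-chromen-4-one, via cis-flavan-4-ol 21 (not isolated)
Conditions: Ru(cod)(2-methylallyl)2 (5 mol %), (R,R)- or (S,S)-1,3-bis[1-(naphthalen-1-yl)ethyl]-4,5-dihydro-1H-imidazol-3-ium tetrafluoroborate (10 mol %), KOt-Bu (15 mol %), H2 (100 bar), toluene–hexane, 25–40 °C; filter, evaporate; Dess–Martin periodinane, NaHCO3, CH2Cl2, 0 °C → rt
Reagents that add atoms: none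
Why: Catalyst-controlled asymmetric hydrogenation of the flavone C2=C3 bond with the ruthenium–N-heterocyclic carbene complex formed in situ, a reaction known for flavones; the chiral carbene selects the Re face of C2 for hydrogen delivery and so sets C2 as S, the remote C2'' centre having no say. Part of the material is reduced further to the flavan-4-ol 21, and buffered Dess–Martin oxidation of the crude mixture converges on the flavanone without touching C2.

Step 11
Reactants: 22 (2S)-5,7-bis(benzyloxy)-2-[4-(benzyloxy)phenyl]-6-[(2S)-1-methylpiperidin-2-yl]-2,3-dihydro-4H-chromen-4-one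
Product: 23 (2S)-5,7-dihydroxy-2-(4-hydroxyphenyl)-6-[(2S)-1-methylpiperidin-2-yl]-2,3-dihydro-4H-chromen-4-one
Conditions: H2 (1 atm), 10% Pd/C, EtOAc–MeOH, rt
Reagents that add atoms: none
Why: Hydrogenolysis of three aryl benzyl ethers over palladium on carbon at ambient pressure; these O–CH2Ph bonds should cleave much faster than the cyclic benzylic C2–O1 and C2''–N bonds or the C4 carbonyl, and the neutral conditions leave both stereocentres alone.

## Compound list

1 | 3,5-bis(benzyloxy)phenol | Oc1cc(OCc2ccccc2)cc(OCc2ccccc2)c1 | starting material
2 | [3,5-bis(benzyloxy)phenoxy]tri(propan-2-yl)silane | CC(C)[Si](Oc1cc(OCc2ccccc2)cc(OCc2ccccc2)c1)(C(C)C)C(C)C | intermediate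
3 | (2,6-bis(benzyloxy)-4-{[tri(propan-2-yl)silyl]oxy}phenyl)lithium | [Li]c1c(OCc2ccccc2)cc(O[Si](C(C)C)(C(C)C)C(C)C)cc1OCc1ccccc1 | intermediate (not isolated)
4 | lithium (2,6-bis(benzyloxy)-4-{[tri(propan-2-yl)silyl]oxy}phenyl)(dimethylamino)methanolate | [Li+].[O-]C(N(C)C)c1c(OCc2ccccc2)cc(O[Si](C(C)C)(C(C)C)C(C)C)cc1OCc1ccccc1 | intermediate (not isolated)
5 | 2,6-bis(benzyloxy)-4-{[tri(propan-2-yl)silyl]oxy}benzaldehyde | O=Cc1c(OCc2ccccc2)cc(O[Si](C(C)C)(C(C)C)C(C)C)cc1OCc1ccccc1 | intermediate
6 | (R)-2-methylpropane-2-sulfinamide | CC(C)(C)[S@@](=O)N | starting material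
7 | (R)-N-[(E)-(2,6-bis(benzyloxy)-4-{[tri(propan-2-yl)silyl]oxy}phenyl)methylidene]-2-methylpropane-2-sulfinamide | CC(C)(C)[S@@](=O)/N=C/c1c(OCc2ccccc2)cc(O[Si](C(C)C)(C(C)C)C(C)C)cc1OCc1ccccc1 | intermediate
8 | 1-bromo-4-chlorobutane | ClCCCCBr | starting material
9 | 4-chlorobutylmagnesium bromide | ClCCCC[Mg]Br | intermediate (not isolated)
10 | (R)-N-[(1S)-1-(2,6-bis(benzyloxy)-4-{[tri(propan-2-yl)silyl]oxy}phenyl)-5-chloropentyl]-2-methylpropane-2-sulfinamide | CC(C)(C)[S@@](=O)N[C@@H](CCCCCl)c1c(OCc2ccccc2)cc(O[Si](C(C)C)(C(C)C)C(C)C)cc1OCc1ccccc1 | intermediate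
11 | (1S)-1-(2,6-bis(benzyloxy)-4-{[tri(propan-2-yl)silyl]oxy}phenyl)-5-chloropentan-1-amine hydrochloride | Cl.N[C@@H](CCCCCl)c1c(OCc2ccccc2)cc(O[Si](C(C)C)(C(C)C)C(C)C)cc1OCc1ccccc1 | intermediate (not isolated)
12 | (2S)-2-(2,6-bis(benzyloxy)-4-{[tri(propan-2-yl)silyl]oxy}phenyl)piperidine | N1CCCC[C@H]1c1c(OCc2ccccc2)cc(O[Si](C(C)C)(C(C)C)C(C)C)cc1OCc1ccccc1 | intermediate
13 | (2S)-2-(2,6-bis(benzyloxy)-4-{[tri(propan-2-yl)silyl]oxy}phenyl)-1-methylpiperidine | CN1CCCC[C@H]1c1c(OCc2ccccc2)cc(O[Si](C(C)C)(C(C)C)C(C)C)cc1OCc1ccccc1 | intermediate
14 | 3,5-bis(benzyloxy)-4-[(2S)-1-methylpiperidin-2-yl]phenol | CN1CCCC[C@H]1c1c(OCc2ccccc2)cc(O)cc1OCc1ccccc1 | intermediate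
15 | 3,5-bis(benzyloxy)-2-iodo-4-[(2S)-1-methylpiperidin-2-yl]phenol | CN1CCCC[C@H]1c1c(OCc2ccccc2)cc(O)c(I)c1OCc1ccccc1 | intermediate
16 | carbon monoxide | [C-]#[O+] | starting material
17 | 1-(benzyloxy)-4-ethynylbenzene | C#Cc1ccc(OCc2ccccc2)cc1 | starting material
18 | 1-{2,4-bis(benzyloxy)-6-hydroxy-3-[(2S)-1-methylpiperidin-2-yl]phenyl}-3-[4-(benzyloxy)phenyl]prop-2-yn-1-one | CN1CCCC[C@H]1c1c(OCc2ccccc2)cc(O)c(C(=O)C#Cc2ccc(OCc3ccccc3)cc2)c1OCc1ccccc1 | intermediate (not isolated)
19 | 1-{2,4-bis(benzyloxy)-6-hydroxy-3-[(2S)-1-methylpiperidin-2-yl]phenyl}-3-[4-(benzyloxy)phenyl]-3-(diethylamino)prop-2-en-1-one (alkene geometry not defined) | CN1CCCC[C@H]1c1c(OCc2ccccc2)cc(O)c(C(=O)C=C(N(CC)CC)c2ccc(OCc3ccccc3)cc2)c1OCc1ccccc1 | intermediate (not isolated)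
20 | 5,7-bis(benzyloxy)-2-[4-(benzyloxy)phenyl]-6-[(2S)-1-methylpiperidin-2-yl]-4H-chromen-4-one | CN1CCCC[C@H]1c1c(OCc2ccccc2)cc2oc(-c3ccc(OCc4ccccc4)cc3)cc(=O)c2c1OCc1ccccc1 | intermediate
21 | (2S,4S)-5,7-bis(benzyloxy)-2-[4-(benzyloxy)phenyl]-6-[(2S)-1-methylpiperidin-2-yl]-3,4-dihydro-2H-chromen-4-ol (2,4-cis expected; C4 is erased on oxidation) | CN1CCCC[C@H]1c1c(OCc2ccccc2)cc2c(c1OCc1ccccc1)[C@@H](O)C[C@@H](c1ccc(OCc3ccccc3)cc1)O2 | intermediate (not isolated)
22 | (2S)-5,7-bis(benzyloxy)-2-[4-(benzyloxy)phenyl]-6-[(2S)-1-methylpiperidin-2-yl]-2,3-dihydro-4H-chromen-4-one | CN1CCCC[C@H]1c1c(OCc2ccccc2)cc2c(c1OCc1ccccc1)C(=O)C[C@@H](c1ccc(OCc3ccccc3)cc1)O2 | intermediate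
23 | (2S)-5,7-dihydroxy-2-(4-hydroxyphenyl)-6-[(2S)-1-methylpiperidin-2-yl]-2,3-dihydro-4H-chromen-4-one | CN1CCCC[C@H]1c1c(O)cc2c(c1O)C(=O)C[C@@H](c1ccc(O)cc1)O2 | target

## Step count and risks

Total step count: 11. Longest linear sequence: 11 steps (1 to 23); compounds 6, 8, 16 and 17 are commercial and enter directly.

**Step 9 (key step).** The most likely failure is diversion of the aroylpalladium intermediate. It may be captured by diethylamine (aminocarbonylation), or, if CO insertion is slow, direct alkynylation may be followed by 5-endo closure. Oxidative addition to an iodide between two oxygen substituents may also be sluggish. The fallback sets out from 15 and avoids both CO and an amine nucleophile: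
- Stille coupling with tributyl(1-ethoxyethenyl)stannane (PdCl2(PPh3)2, toluene, 100 °C) would give the enol ether 3,5-bis(benzyloxy)-2-(1-ethoxyethenyl)-4-[(2S)-1-methylpiperidin-2-yl]phenol F1.
- Dilute aqueous HCl hydrolyses it to the methyl ketone 1-{2,4-bis(benzyloxy)-6-hydroxy-3-[(2S)-1-methylpiperidin-2-yl]phenyl}ethan-1-one F2.
- Claisen–Schmidt condensation with 4-(benzyloxy)benzaldehyde (KOH, EtOH) would give the chalcone (2E)-1-{2,4-bis(benzyloxy)-6-hydroxy-3-[(2S)-1-methylpiperidin-2-yl]phenyl}-3-[4-(benzyloxy)phenyl]prop-2-en-1-one F3.
- Oxidative cyclisation (catalytic I2 in DMSO, 120 °C) comes back to the route at flavone 20.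

**Step 4.** The most likely failure is poor facial selectivity, because an ortho benzyloxy oxygen can chelate magnesium together with the imine nitrogen and open a non-chair pathway. Addition to the electron-rich, doubly ortho-substituted aldimine may also be slow. The fallback sets out from 2 through the aryllithium 3:
- Addition to tert-butyl 2-oxopiperidine-1-carboxylate (THF, −78 °C) should open the lactam to tert-butyl N-[5-(2,6-bis(benzyloxy)-4-{[tri(propan-2-yl)silyl]oxy}phenyl)-5-oxopentyl]carbamate F4.
- CF3CO2H removes the carbamate, and on neutralisation the amino ketone condenses to the cyclic imine 6-(2,6-bis(benzyloxy)-4-{[tri(propan-2-yl)silyl]oxy}phenyl)-2,3,4,5-tetrahydropyridine F5.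
- Asymmetric hydrogenation ([Ir(cod)Cl]2 with a chiral bisphosphine, H2, ligand antipode chosen for the S amine) comes back to the route at 12.

This path also bypasses the acidic auxiliary cleavage of step 5.

**Step 10.** The most likely failures are low conversion (the peri benzyloxy group at C5 and the tertiary amine can hinder or occupy ruthenium), insufficient facial selectivity at C2, or partial arene hydrogenation. The fallback sets out from 20:
- Conjugate reduction with LiBH(s-Bu)3 (THF, −78 °C) would give 22 together with its C2 epimer (2R)-5,7-bis(benzyloxy)-2-[4-(benzyloxy)phenyl]-6-[(2S)-1-methylpiperidin-2-yl]-2,3-dihydro-4H-chromen-4-one F6.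
- The two are diastereomers because of C2'' and are separated by chromatography or crystallisation.
- F6 is re-equilibrated with a mild base (NaOAc, EtOH, heat) through reversible opening of ring C and recycled, so the material comes back to the route at 22.

**Step 2.** The most likely failure is deprotonation at a benzylic OCH2Ph position followed by [1,2]-Wittig rearrangement, or attack of butyllithium at silicon, in place of ring lithiation. The fallback sets out from 1:
- Vilsmeier–Haack formylation (POCl3, DMF, MeCN, 0 °C → rt) para to the hydroxyl would give the iminium salt {[2,6-bis(benzyloxy)-4-hydroxyphenyl]methylidene}dimethylazanium chloride F7.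
- Aqueous NaOAc hydrolyses it to 2,6-bis(benzyloxy)-4-hydroxybenzaldehyde F8; the minor product of ortho formylation is removed by chromatography.
- Silylation (i-Pr3SiCl, imidazole, DMF) comes back to the route at 5.

## Further compounds

F1 | step 9 | 3,5-bis(benzyloxy)-2-(1-ethoxyethenyl)-4-[(2S)-1-methylpiperidin-2-yl]phenol | CN1CCCC[C@H]1c1c(OCc2ccccc2)cc(O)c(C(=C)OCC)c1OCc1ccccc1
F2 | step 9 | 1-{2,4-bis(benzyloxy)-6-hydroxy-3-[(2S)-1-methylpiperidin-2-yl]phenyl}ethan-1-one | CN1CCCC[C@H]1c1c(OCc2ccccc2)cc(O)c(C(C)=O)c1OCc1ccccc1
F3 | step 9 | (2E)-1-{2,4-bis(benzyloxy)-6-hydroxy-3-[(2S)-1-methylpiperidin-2-yl]phenyl}-3-[4-(benzyloxy)phenyl]prop-2-en-1-one | CN1CCCC[C@H]1c1c(OCc2ccccc2)cc(O)c(C(=O)/C=C/c2ccc(OCc3ccccc3)cc2)c1OCc1ccccc1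
F4 | step 4 | tert-butyl N-[5-(2,6-bis(benzyloxy)-4-{[tri(propan-2-yl)silyl]oxy}phenyl)-5-oxopentyl]carbamate | CC(C)(C)OC(=O)NCCCCC(=O)c1c(OCc2ccccc2)cc(O[Si](C(C)C)(C(C)C)C(C)C)cc1OCc1ccccc1
F5 | step 4 | 6-(2,6-bis(benzyloxy)-4-{[tri(propan-2-yl)silyl]oxy}phenyl)-2,3,4,5-tetrahydropyridine | C1CCN=C(C1)c1c(OCc2ccccc2)cc(O[Si](C(C)C)(C(C)C)C(C)C)cc1OCc1ccccc1
F6 | step 10 | (2R)-5,7-bis(benzyloxy)-2-[4-(benzyloxy)phenyl]-6-[(2S)-1-methylpiperidin-2-yl]-2,3-dihydro-4H-chromen-4-one | CN1CCCC[C@H]1c1c(OCc2ccccc2)cc2c(c1OCc1ccccc1)C(=O)C[C@H](c1ccc(OCc3ccccc3)cc1)O2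
F7 | step 2 | {[2,6-bis(benzyloxy)-4-hydroxyphenyl]methylidene}dimethylazanium chloride | C[N+](C)=Cc1c(OCc2ccccc2)cc(O)cc1OCc1ccccc1.[Cl-]
F8 | step 2 | 2,6-bis(benzyloxy)-4-hydroxybenzaldehyde | O=Cc1c(OCc2ccccc2)cc(O)cc1OCc1ccccc1
A1 | alternative 1 | 3-(benzyloxy)-2-{(1S,2E)-1-[but-3-en-1-yl(methyl)amino]-3-phenylprop-2-en-1-yl}-5-(methoxymethoxy)phenol | C=CCCN(C)[C@@H](/C=C/c1ccccc1)c1c(O)cc(OCOC)cc1OCc2ccccc2
A2 | alternative 1 | 2-(benzyloxy)-6-hydroxy-4-(methoxymethoxy)benzaldehyde | O=Cc1c(O)cc(OCOC)cc1OCc1ccccc1
A3 | alternative 1 | N-methylbut-3-en-1-amine | C=CCCNC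
A4 | alternative 1 | [(E)-2-phenylethenyl]boronic acid | OB(O)/C=C/c1ccccc1
A5 | alternative 2 | (4S)-5-(benzyloxy)-4-(4-chlorobutyl)-7-(methoxymethoxy)-3,4-dihydro-1,2,3-benzoxathiazine 2,2-dioxide | O=S1(=O)N[C@@H](CCCCCl)c2c(OCc3ccccc3)cc(OCOC)cc2O1
A6 | alternative 2 | 3-(benzyloxy)-2-(5-chloropentyl)-5-(methoxymethoxy)phenyl sulfamate | NS(=O)(=O)Oc1cc(OCOC)cc(OCc2ccccc2)c1CCCCCCl
A7 | alternative 3 | (2S)-5,7-bis(benzyloxy)-2-{4-[(benzyloxycarbonyl)oxy]phenyl}-6-[(2S)-1-methylpiperidin-2-yl]chroman-4-one | CN1CCCC[C@H]1c1c(OCc2ccccc2)cc2c(c1OCc3ccccc3)C(=O)C[C@@H](c4ccc(OC(=O)OCc5ccccc5)cc4)O2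
A8 | alternative 3 | (3S)-3-{3,5-bis(benzyloxy)-4-[(2S)-1-methylpiperidin-2-yl]phenoxy}-3-(4-{[(benzyloxy)carbonyl]oxy}phenyl)propanoic acid | CN1CCCC[C@H]1c1c(OCc2ccccc2)cc(O[C@@H](CC(=O)O)c2ccc(OC(=O)OCc3ccccc3)cc2)cc1OCc1ccccc1
A9 | alternative 3 | ethyl (3R)-3-(4-{[(benzyloxy)carbonyl]oxy}phenyl)-3-hydroxypropanoate | CCOC(=O)C[C@@H](O)c1ccc(OC(=O)OCc2ccccc2)cc1
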